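## Retrosynthetic overview

1. The target is epioritin-(4β→6)-oritin-(4α→6)-epioritin-4α-ol. Both interflavan bonds are cut at benzylic C4 (C4 electrophile plus phenolic A-ring nucleophile), the upper bond last.
2. Upper unit: 4β-benzylsulfanyl-epioritin, made from teracacidin. Middle unit: the 3β,4β-epoxide of a flav-3-ene. Lower unit: teracacidin, made by Woodward cis-hydroxylation of the same flav-3-ene.
3. All three units come from one (2S)-flav-3-ene, which comes from a 2,4-cis-flavan-4-ol.
4. The flavan-4-ol comes from a 2'-hydroxychalcone by a chalcone-isomerase-like oxa-Michael closure of ring C, run as a dynamic kinetic resolution. The chalcone comes from gallacetophenone and 4-(benzyloxy)benzaldehyde.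
5. Ring order: ring C of every unit is formed once, in step 3; the aromatic rings are bought; afterwards only C–C couplings follow (lower + middle, then upper).

Assumption: flavan numbering is used for every unit, and α/β refer to the usual drawing (α = the face that carries the 2-aryl group).

## Route

Step 1
Reactants: 1 gallacetophenone (1-(2,3,4-trihydroxyphenyl)ethan-1-one)
Product: 2 di-O-benzylgallacetophenone (1-[3,4-bis(benzyloxy)-2-hydroxyphenyl]ethan-1-one)
Conditions: BnBr (2.1 equiv), K2CO3, acetone, reflux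
Reagents that add atoms: benzyl bromide, BrCc1ccccc1
Why: Williamson etherification; the 2-OH is hydrogen-bonded to the ketone and much less nucleophilic, so only the 3- and 4-OH are benzylated and the phenol needed for ring closure stays free.

Step 2
Reactants: 2 di-O-benzylgallacetophenone; 3 para-benzyloxybenzaldehyde (4-(benzyloxy)benzaldehyde)
Product: 4 chalcone ((E)-1-[3,4-bis(benzyloxy)-2-hydroxyphenyl]-3-[4-(benzyloxy)phenyl]prop-2-en-1-one)
Conditions: KOH, EtOH, rt
Reagents that add atoms: none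
Why: Claisen–Schmidt condensation of a methyl ketone with a non-enolisable aldehyde; E1cB dehydration of the aldol gives the E-enone.

Step 3
Reactants: 4 chalcone
Product: 6 cis-flavan-4-ol ((2S,4S)-7,8-bis(benzyloxy)-2-[4-(benzyloxy)phenyl]chroman-4-ol), via racemic flavanone 5 (not isolated)
Conditions: DBU (cat.), MeCN, 50 °C; then RuCl[(S,S)-TsDPEN](p-cymene) (2 mol %), HCO2H–DBU (1:1.2), MeCN, 40 °C
Reagents that add atoms: none
Why: Proposed new method: DBU effects the 6-endo oxa-Michael closure of ring C (the chalcone isomerase step) to racemic 5, which keeps racemising by E1cB ring opening and re-closure, while the (S,S)-ruthenium hydride reduces only (2S)-5 and only from the face that gives the 4S alcohol, so C2 (aryl α) and C4 (OH α, cis) are set together under catalyst control; the closest known reactions are the Noyori–Ikariya transfer-hydrogenative kinetic resolution of flavanones and the dynamic kinetic resolution of 2-substituted chroman-4-ones through retro-oxa-Michael racemisation.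

Step 4
Reactants: 6 cis-flavan-4-ol
Product: 7 flav-3-ene ((2S)-7,8-bis(benzyloxy)-2-[4-(benzyloxy)phenyl]-2H-chromene)
Conditions: Burgess reagent, THF, 50 °C, dark
Reagents that add atoms: none
Why: Burgess dehydration of the benzylic alcohol under neutral conditions gives the C3=C4 alkene; C2 is not involved, and without acid or strong base the allylic aryl ether neither ionises nor isomerises.

Step 5
Reactants: 7 flav-3-ene
Product: 10 tri-O-benzylteracacidin ((2R,3R,4R)-7,8-bis(benzyloxy)-2-[4-(benzyloxy)phenyl]chroman-3,4-diol; all-cis), via trans-iodoacetate 8 (not isolated), via cis-hydroxyacetate 9 (not isolated)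
Conditions: I2 (1.05 equiv), AgOAc (2.2 equiv), AcOH, rt, dark; then H2O, 50 °C; then K2CO3 (cat.), MeOH, rt
Reagents that add atoms: silver acetate, CC(=O)[O-].[Ag+]
Why: Woodward cis-hydroxylation: iodine adds anti to the 2-aryl group (β face), acetate enters at benzylic C4 from the α face, and silver-assisted displacement of iodide by the neighbouring acetate gives an α-face acetoxonium ion that water opens at its carbenium carbon, so both C–O bonds end on the face of the aryl group (3R,4R), opposite to what osmylation gives; both hydroxyl oxygens come from the acetate.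

Step 6
Reactants: 10 tri-O-benzylteracacidin
Product: 11 teracacidin (epioritin-4α-ol; (2R,3R,4R)-2-(4-hydroxyphenyl)chroman-3,4,7,8-tetrol)
Conditions: H2 (1 atm), Pd/C, EtOAc–MeOH, Et3N (trace), rt, stopped after 3 equiv H2
Reagents that add atoms: none
Why: Hydrogenolysis of aryl benzyl ethers; in neutral, amine-buffered medium these cleave much faster than the equatorial benzylic 4α-OH, so no stereocentre is touched.

Step 7
Reactants: 7 flav-3-ene; 11 teracacidin (2 equiv)
Product: 13 tri-O-benzyl dimer (7,8,4'-tri-O-benzyl-oritin-(4α→6)-epioritin-4α-ol; upper unit 2R,3S,4R; lower unit 2R,3R,4R), via β-epoxide 12 (not isolated)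
Conditions: DMDO, acetone, −40 → 0 °C, evaporate cold; then 11, (CF3)2CHOH–CH2Cl2, −20 °C → rt
Reagents that add atoms: dimethyldioxirane, CC1(C)OO1
Why: DMDO epoxidises the electron-rich styrenic alkene anti to the 2-aryl group, and the fluoroalcohol-promoted Friedel–Crafts opening at benzylic C4 by the most nucleophilic carbon of 11 (C6, ortho to 7-OH and para to O1) goes with inversion, which sets 3β-OH and 4α-aryl (3S,4R) of the middle unit; the benzyl-capped A-ring of the electrophile cannot compete as a nucleophile.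

Step 8
Reactants: 13 tri-O-benzyl dimer
Product: 14 dimer (oritin-(4α→6)-epioritin-4α-ol)
Conditions: H2 (1 atm), Pd/C, EtOAc–MeOH, Et3N (trace), rt
Reagents that add atoms: none
Why: Hydrogenolysis of the three aryl benzyl ethers; the C4–C6 interflavan bond of a 5-deoxy flavan and the equatorial 4α-OH are stable under these neutral conditions.

Step 9
Reactants: 11 teracacidin
Product: 15 4β-(benzylsulfanyl)epioritin ((2R,3S,4S)-4-(benzylsulfanyl)-2-(4-hydroxyphenyl)chroman-3,7,8-triol)
Conditions: BnSH (10 equiv), AcOH, 100 °C, N2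
Reagents that add atoms: benzyl mercaptan, SCc1ccccc1
Why: Acid-catalysed SN1 thiolysis of the flavan-3,4-diol: the C4 cation (stabilised by the para 7-OH) is captured by the large excess of thiol trans to the axial 3α-OH, giving the 4β thioether (4S) and outrunning self-condensation.

Step 10
Reactants: 15 4β-(benzylsulfanyl)epioritin; 14 dimer (2.5 equiv)
Product: 16 epioritin-(4β→6)-oritin-(4α→6)-epioritin-4α-ol (target; upper unit 2R,3R,4S; middle unit 2R,3S,4R; lower unit 2R,3R,4R)
Conditions: AgBF4 (2.5 equiv), THF, 0 °C, dark; unreacted 14 recovered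
Reagents that add atoms: none
Why: Thiophilic activation by AgBF4 frees the C4 cation of the epioritin unit under neutral conditions that leave the terminal 4α-OH of 14 alone, and the only unhindered nucleophilic carbon of 14 (C6 of its upper unit) attacks trans to the axial 3α-OH to give the 4β bond (4S), as in known silver-mediated couplings of free phenolic 4-thioflavans; excess 14 limits self-condensation of 15 and the yield will be modest.

## Compound list

1 | gallacetophenone (1-(2,3,4-trihydroxyphenyl)ethan-1-one) | CC(=O)c1ccc(O)c(O)c1O | starting material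
2 | di-O-benzylgallacetophenone (1-[3,4-bis(benzyloxy)-2-hydroxyphenyl]ethan-1-one) | CC(=O)c1ccc(OCc2ccccc2)c(OCc2ccccc2)c1O | intermediate
3 | 4-(benzyloxy)benzaldehyde | O=Cc1ccc(OCc2ccccc2)cc1 | starting material
4 | chalcone, (E)-1-[3,4-bis(benzyloxy)-2-hydroxyphenyl]-3-[4-(benzyloxy)phenyl]prop-2-en-1-one | O=C(/C=C/c1ccc(OCc2ccccc2)cc1)c1ccc(OCc2ccccc2)c(OCc2ccccc2)c1O | intermediate
5 | racemic flavanone, 7,8-bis(benzyloxy)-2-[4-(benzyloxy)phenyl]chroman-4-one (both enantiomers, interconverting) | O=C1CC(c2ccc(OCc3ccccc3)cc2)Oc2c1ccc(OCc1ccccc1)c2OCc1ccccc1 | intermediate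
6 | cis-flavan-4-ol, (2S,4S)-7,8-bis(benzyloxy)-2-[4-(benzyloxy)phenyl]chroman-4-ol | c1cc2c(c(OCc3ccccc3)c1OCc1ccccc1)O[C@H](c1ccc(OCc3ccccc3)cc1)C[C@@H]2O | intermediate
7 | flav-3-ene, (2S)-7,8-bis(benzyloxy)-2-[4-(benzyloxy)phenyl]-2H-chromene | c1cc2c(c(OCc3ccccc3)c1OCc1ccccc1)O[C@H](c1ccc(OCc3ccccc3)cc1)C=C2 | intermediate
8 | trans-iodoacetate, (2R,3R,4R)-7,8-bis(benzyloxy)-2-[4-(benzyloxy)phenyl]-3-iodochroman-4-yl acetate (3β-I, 4α-OAc) | c1cc2c(c(OCc3ccccc3)c1OCc1ccccc1)O[C@H](c1ccc(OCc3ccccc3)cc1)[C@@H](I)[C@@H]2OC(C)=O | intermediate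
9 | cis-hydroxyacetate, (2R,3R,4R)-7,8-bis(benzyloxy)-2-[4-(benzyloxy)phenyl]-4-hydroxychroman-3-yl acetate | c1cc2c(c(OCc3ccccc3)c1OCc1ccccc1)O[C@H](c1ccc(OCc3ccccc3)cc1)[C@H](OC(C)=O)[C@@H]2O | intermediate
10 | tri-O-benzylteracacidin, (2R,3R,4R)-7,8-bis(benzyloxy)-2-[4-(benzyloxy)phenyl]chroman-3,4-diol | c1cc2c(c(OCc3ccccc3)c1OCc1ccccc1)O[C@H](c1ccc(OCc3ccccc3)cc1)[C@H](O)[C@@H]2O | intermediate
11 | teracacidin (epioritin-4α-ol), (2R,3R,4R)-2-(4-hydroxyphenyl)chroman-3,4,7,8-tetrol | c1cc2c(c(O)c1O)O[C@H](c1ccc(O)cc1)[C@H](O)[C@@H]2O | intermediate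
12 | β-epoxide, (2R,3S,4S)-7,8-bis(benzyloxy)-2-[4-(benzyloxy)phenyl]-3,4-epoxychroman (oxygen anti to the 2-aryl group) | c1cc2c(c(OCc3ccccc3)c1OCc1ccccc1)O[C@H](c1ccc(OCc3ccccc3)cc1)[C@H]3O[C@@H]23 | intermediate
13 | tri-O-benzyl dimer, 7,8,4'-tri-O-benzyl-oritin-(4α→6)-epioritin-4α-ol | c1cc2c(c(OCc3ccccc3)c1OCc1ccccc1)O[C@H](c1ccc(OCc3ccccc3)cc1)[C@@H](O)[C@@H]2c1cc2c(c(O)c1O)O[C@H](c1ccc(O)cc1)[C@H](O)[C@@H]2O | intermediate
14 | dimer, oritin-(4α→6)-epioritin-4α-ol | c1cc2c(c(O)c1O)O[C@H](c1ccc(O)cc1)[C@@H](O)[C@@H]2c1cc2c(c(O)c1O)O[C@H](c1ccc(O)cc1)[C@H](O)[C@@H]2O | intermediate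
15 | 4β-(benzylsulfanyl)epioritin, (2R,3S,4S)-4-(benzylsulfanyl)-2-(4-hydroxyphenyl)chroman-3,7,8-triol | c1cc2c(c(O)c1O)O[C@H](c1ccc(O)cc1)[C@H](O)[C@H]2SCc1ccccc1 | intermediate
16 | epioritin-(4β→6)-oritin-(4α→6)-epioritin-4α-ol (CNP0140823.2) | Oc1ccc([C@H]2Oc3c(ccc(O)c3O)[C@H](c3cc4c(c(O)c3O)O[C@H](c3ccc(O)cc3)[C@@H](O)[C@@H]4c3cc4c(c(O)c3O)O[C@H](c3ccc(O)cc3)[C@H](O)[C@@H]4O)[C@H]2O)cc1 | target

## Step count and risks

Total: 10 steps. Longest linear sequence: 9 steps (1 → 2 → 4 → 6 → 7 → 10 → 11 → 13 → 14 → 16; step 9 is a side branch from 11).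

The three steps most likely to fail:

Step 3. The dynamic ring closure is untested on this substrate; the open chalcone may be reduced instead, or the ee may be low. The fallback sets C2 by C–C bond formation instead of ring closure. It sets out from 2: condensation with N,N-dimethylformamide dimethyl acetal gives the enaminone F1, which closes in HCl/CH2Cl2 to the chromone F2. Conjugate addition of 4-(benzyloxy)phenylboronic acid under Pd(OCOCF3)2 with the t-BuPyOx enantiomer that gives 2S (expected (R) from the cyclohexenone model; to be checked on the first run) gives the (2S)-flavanone F3. NaBH4 in MeOH–THF at 0 °C, with hydride entering anti to the equatorial aryl group, then comes back to the route at 6.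

Step 5. On this electron-rich flavene the iodonium route may suffer migration of the 2-aryl group to C3, ring iodination, or C4 epimerisation of the benzylic acetate. The fallback sets out from 7: NBS in wet THF gives the trans-bromohydrin F4 (3β-Br, 4α-OH). K2CO3 in acetone closes it by intramolecular SN2 to the α-epoxide F5, with the oxygen now syn to the 2-aryl group. DMSO with catalytic BF3·OEt2, then Et3N (Kornblum-type oxidation at benzylic C4), gives the 2,3-cis-dihydroflavonol F6. NaBH4 at −40 °C, with hydride from the β face and anti to both α substituents, comes back to the route at 10.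

Step 7. The epoxide may rearrange to a ketone, or 11 may be alkylated on oxygen instead of carbon. The fallback uses the classical diol electrophile and sets out from 7: OsO4 (cat.) with N-methylmorpholine N-oxide in acetone–water gives the 2,3-trans-3,4-cis diol F7 (osmylation anti to the aryl group). Hydrogenolysis over Pd/C gives free oritin-4β-ol F8. Its condensation with excess 11 in 0.1 M aqueous HCl–dioxane at rt (the axial 4β-OH of F8 ionises; the equatorial 4α-OH of 11 does not) comes back to the route at 14, bypassing 13.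

## Further compounds

F1 | step 3 | enaminone, (E)-1-[3,4-bis(benzyloxy)-2-hydroxyphenyl]-3-(dimethylamino)prop-2-en-1-one | CN(C)/C=C/C(=O)c1ccc(OCc2ccccc2)c(OCc2ccccc2)c1O
F2 | step 3 | chromone, 7,8-bis(benzyloxy)-4H-chromen-4-one | O=c1ccoc2c1ccc(OCc1ccccc1)c2OCc1ccccc1
F3 | step 3 | (2S)-flavanone, (2S)-7,8-bis(benzyloxy)-2-[4-(benzyloxy)phenyl]chroman-4-one | c1cc2c(c(OCc3ccccc3)c1OCc1ccccc1)O[C@H](c1ccc(OCc3ccccc3)cc1)CC2=O
F4 | step 5 | trans-bromohydrin, (2R,3S,4R)-7,8-bis(benzyloxy)-2-[4-(benzyloxy)phenyl]-3-bromochroman-4-ol | c1cc2c(c(OCc3ccccc3)c1OCc1ccccc1)O[C@H](c1ccc(OCc3ccccc3)cc1)[C@@H](Br)[C@@H]2O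
F5 | step 5 | α-epoxide, (2R,3R,4R)-7,8-bis(benzyloxy)-2-[4-(benzyloxy)phenyl]-3,4-epoxychroman | c1cc2c(c(OCc3ccccc3)c1OCc1ccccc1)O[C@H](c1ccc(OCc3ccccc3)cc1)[C@@H]3O[C@H]23
F6 | step 5 | 2,3-cis-dihydroflavonol, (2R,3S)-7,8-bis(benzyloxy)-2-[4-(benzyloxy)phenyl]-3-hydroxychroman-4-one | c1cc2c(c(OCc3ccccc3)c1OCc1ccccc1)O[C@H](c1ccc(OCc3ccccc3)cc1)[C@H](O)C2=O
F7 | step 7 | tri-O-benzyl-oritin-4β-ol, (2R,3S,4S)-7,8-bis(benzyloxy)-2-[4-(benzyloxy)phenyl]chroman-3,4-diol | c1cc2c(c(OCc3ccccc3)c1OCc1ccccc1)O[C@H](c1ccc(OCc3ccccc3)cc1)[C@@H](O)[C@H]2O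
F8 | step 7 | oritin-4β-ol, (2R,3S,4S)-2-(4-hydroxyphenyl)chroman-3,4,7,8-tetrol | c1cc2c(c(O)c1O)O[C@H](c1ccc(O)cc1)[C@@H](O)[C@H]2O
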